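**Assumption:** the target has no stereogenic element and is treated as a conformationally mobile macrocycle; the phosphonium salt 4 is taken as a purchasable reagent.

## Analysis of the target

The target 21 is a macrocyclic bis(bibenzyl) of the marchantin type. Four benzene rings are joined into a 17-membered ring by two diaryl ether oxygens and two CH2CH2 bridges. Ring A carries the bridge carbon at C1, the ether oxygen to ring B at C3 and hydroxyls at C4 and C5. Ring B is a para-phenylene with the ether oxygen at C1 and the bridge carbon at C4. Ring C carries the bridge at C1, the ether oxygen to ring D at C2 and hydroxyls at C3 and C4, and ring D is an ortho-phenylene. There is no stereocentre, and the ethano bridges make stable atropisomers unlikely, so no stereocontrol is needed. The two catechols are oxidation-prone and are carried as methyl ethers until the last step. The difficulty lies in closing a 17-membered ring that contains a para-phenylene and in making two diaryl ether links at carbons flanked by oxygen (ring A C3, ring C C2). The strategy rests on ring B: it bears only the oxygen at C1 and the carbon at C4, so its six carbons can come from C3–C6 of a 5-acyl-2-pyrone and the two carbons of an aryloxyacetylene whose oxygen already sits on ring A.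

## Retrosynthetic reasoning

**21 back to 20.** The four O–CH3 bonds are cut. The catechols would interfere with every base- and metal-mediated step, and the methyl ethers already reside in 1 and 7 and tolerate organolithium, heat and acid. The forward step is an exhaustive Lewis-acid demethylation that leaves both diaryl ethers intact.

**20 back to 19.** The benzylic CH2 on ring B is traced back to a ketone. This carbonyl is what the acyl group of the pyrone leaves behind, and it is also what makes the pyrone electron-poor enough to react. The forward step is a deoxygenation of a para-aryloxy aryl ketone, which is helped by the ring B oxygen stabilising the benzylic cation.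

**19 back to 17 (through 18).** Ring B is cut at C1–C2 and C5–C6, the two bonds a [4+2] addition makes between an alkyne (ring B C1 and C6) and a 2-pyrone (ring B C2–C5), and the lactone bridge is restored. Cutting here avoids forming the ring A C3–O–ring B ether as such. That bond would otherwise need an activating group on ring B that must later be erased, or a coupling next to two oxygen substituents on ring A. One operation then builds ring B and closes the macrocycle. The forward reaction must be intramolecular, must orient the ether oxygen para to the acyl carbon, and must aromatise by a decarboxylative cycloreversion of 18.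

**17 back to 13 and 15 (through 16).** The CH2–C(=O) bond between the ring C benzylic carbon and the ketone is cut. Ring C then arrives as a benzylic nucleophile grown from the formyl carbon of 7, and all five pyrone carbons plus the ketone carbon arrive as 15, one step from 14. The forward acylation must tolerate the pyrone and the terminal alkyne, which points to a weakly basic benzylzinc reagent under palladium catalysis.

**13 back to 11 and 9 (through 12 and 10).** The ynol ether needs an organolithium base for its formation, so it must exist before the pyrone is attached. It is also acid-labile, so it is unmasked as late as possible from the dichlorovinyl ether of 9, which is inert to carbonate, alkoxide, hydride and heat. The benzylic alcohol passes through the unmasking as its lithium alkoxide in 10 and is chlorinated afterwards under non-acidic conditions.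

**9 back to 8, then 6 and 7.** The ring C C2–O bond is cut. In 7 the fluorine sits ortho to the formyl group, which activates the displacement and later becomes the benzylic carbon. The ring D C–O bond has no such activation, so ring D is the nucleophile.

**6 back to 5, then 3 and 4.** The CH2–CH2 bridge between rings A and D is cut as an alkene, made by olefination of the ring A aldehyde with the ring D benzylic phosphonium salt. The reduction must spare the two C–Cl bonds, so hydrogen is transferred without a hydrogenation catalyst.

**3 back to 1 and 2.** The two future alkyne carbons are placed on the single free phenol of 1 at the outset. The dichlorovinyl ether then serves as its own protecting group, and the route needs no protection or deprotection step.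

## Alternatives that were turned down

**Alternative 1:** The ring A C3–O bond is disconnected oxidatively. The seco bis-phenol A2 (a 3,5-dibromo-4-hydroxyphenyl ring A and a 3,5-dichloro-4-hydroxyphenyl ring B) would be electrolysed at constant current and the crude reduced with zinc to give the macrocycle A1. In its favour, the most congested bond of the target forms at room temperature and the halogens direct the coupling. Against it, A1 still carries a bromine where the target has the ring A C5 hydroxyl and two chlorines on ring B. Reaching 21 then needs a C–Br to C–OH exchange, two hydrodechlorinations and the demethylation. The electron-rich dimethoxy ring C is a second site for anodic oxidation, and ring closure competes with dimerisation at the electrode. It is milder in the closing step than the chosen route, but the chosen route leaves nothing on ring B to remove and finishes in two steps after the closure.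

**Alternative 2:** The same ether is disconnected at the O–ring B C1 bond. The phenoxide of the seco compound A4 would displace fluoride from its 4-fluoro-3-nitrophenyl ring B under carbonate base at high dilution to give A3. This is the most reliable closure of the four: addition–elimination macrocyclisations of this kind are well established and the open-chain precursor is built from cheap parts. On reliability of the ring closure it is stronger than the chosen strategy. Its cost is the nitro group on ring B of A3, which must be reduced, diazotised and reductively removed before demethylation. The chosen strategy is offered in its place because ring B is built without an auxiliary group and the sequence after closure is two steps.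

**Alternative 3:** The ring C C1–C(=O) bond is disconnected. The arylacetic acid A6 would be converted into its acid chloride and closed by Lewis-acid acylation onto ring C to give the ketone A5. It is short and A5 needs the same two closing steps as 19. The weakness is site selectivity. Ring C of A6 offers C1 (para to methoxy, ortho to the bulky aryloxy group) and the position para to the aryloxy group, and ring A is equally activated and closer. Arylacetyl chlorides also tend to form ketenes or lose CO under Lewis acids. In the chosen route the position of the ketone and of both new ring bonds is fixed by construction, at the price of a less precedented closure.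

Key step: step 10

## Route

**Step 1**
Reactants: 1 3-hydroxy-4,5-dimethoxybenzaldehyde; 2 trichloroethylene
Product: 3 3-{[(E)-1,2-dichloroethenyl]oxy}-4,5-dimethoxybenzaldehyde
Conditions: K2CO3, DMF, 70 °C
Reagents that add atoms: none
Why: Base eliminates HCl from 2 to dichloroacetylene in situ and the phenoxide adds anti across it, a known route to aryl (E)-1,2-dichlorovinyl ethers; the aldehyde has no enolisable hydrogen and is unaffected.

**Step 2**
Reactants: 3 3-{[(E)-1,2-dichloroethenyl]oxy}-4,5-dimethoxybenzaldehyde; 4 (2-hydroxybenzyl)triphenylphosphonium bromide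
Product: 5 2-[2-(3-{[(E)-1,2-dichloroethenyl]oxy}-4,5-dimethoxyphenyl)ethenyl]phenol (E/Z mixture at the stilbene bond)
Conditions: KOtBu (2.1 equiv), THF, 0 °C → rt
Reagents that add atoms: none
Why: Wittig olefination; the first equivalent of base forms the phenoxide and the second the semi-stabilised ylide. The alkene geometry is irrelevant because it is reduced next, and the dichlorovinyl ether is inert to alkoxide.

**Step 3**
Reactants: 5 2-[2-(3-{[(E)-1,2-dichloroethenyl]oxy}-4,5-dimethoxyphenyl)ethenyl]phenol
Product: 6 2-[2-(3-{[(E)-1,2-dichloroethenyl]oxy}-4,5-dimethoxyphenyl)ethyl]phenol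
Conditions: TsNHNH2, NaOAc, THF–H2O, reflux
Reagents that add atoms: none
Why: Diimide reduction; concerted syn hydrogen transfer should reduce the unpolarised 1,2-diarylethene, while the trisubstituted chlorinated enol ether is a poor acceptor and the C–Cl bonds, which a Pd/C hydrogenation would cleave, are untouched.

**Step 4**
Reactants: 6 2-[2-(3-{[(E)-1,2-dichloroethenyl]oxy}-4,5-dimethoxyphenyl)ethyl]phenol; 7 2-fluoro-3,4-dimethoxybenzaldehyde
Product: 8 2-{2-[2-(3-{[(E)-1,2-dichloroethenyl]oxy}-4,5-dimethoxyphenyl)ethyl]phenoxy}-3,4-dimethoxybenzaldehyde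
Conditions: K2CO3, DMF, 120 °C
Reagents that add atoms: none
Why: SNAr; the phenoxide adds at the fluorine-bearing carbon ortho to the formyl group, which stabilises the Meisenheimer adduct, and fluoride leaves. The dichlorovinyl ether is itself made in this base and solvent and should survive.

**Step 5**
Reactants: 8 2-{2-[2-(3-{[(E)-1,2-dichloroethenyl]oxy}-4,5-dimethoxyphenyl)ethyl]phenoxy}-3,4-dimethoxybenzaldehyde
Product: 9 (2-{2-[2-(3-{[(E)-1,2-dichloroethenyl]oxy}-4,5-dimethoxyphenyl)ethyl]phenoxy}-3,4-dimethoxyphenyl)methanol
Conditions: NaBH4, MeOH–THF, 0 °C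
Reagents that add atoms: none
Why: Borohydride reduction of an aryl aldehyde; ethers and the dichlorovinyl group are inert to hydride.

**Step 6**
Reactants: 9 (2-{2-[2-(3-{[(E)-1,2-dichloroethenyl]oxy}-4,5-dimethoxyphenyl)ethyl]phenoxy}-3,4-dimethoxyphenyl)methanol
Product: 11 (2-{2-[2-(3-(ethynyloxy)-4,5-dimethoxyphenyl)ethyl]phenoxy}-3,4-dimethoxyphenyl)methanol, via dilithium alkoxide–acetylide 10 (not isolated)
Conditions: n-BuLi (3.3 equiv), THF, −78 → −40 °C; then MeOH, H2O
Reagents that add atoms: none
Why: Known conversion of 1,2-dichlorovinyl ethers into ynol ethers: deprotonation, loss of LiCl to the chloroalkyne, then lithium–chlorine exchange. One further equivalent of base holds the alcohol as its alkoxide, and a non-acidic quench protects the ynol ether.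

**Step 7**
Reactants: 11 (2-{2-[2-(3-(ethynyloxy)-4,5-dimethoxyphenyl)ethyl]phenoxy}-3,4-dimethoxyphenyl)methanol
Product: 13 1-(chloromethyl)-2-{2-[2-(3-(ethynyloxy)-4,5-dimethoxyphenyl)ethyl]phenoxy}-3,4-dimethoxybenzene, via benzylic mesylate 12 (not isolated)
Conditions: MsCl, Et3N, CH2Cl2, 0 °C; then LiCl, THF, 0 °C → rt
Reagents that add atoms: lithium chloride, [Li+].[Cl-]; methanesulfonyl chloride, CS(=O)(=O)Cl (either can supply the chlorine)
Why: Mesylation followed by chloride displacement; the para-methoxybenzylic mesylate is displaced readily, and the amine-buffered medium never exposes the acid-labile ynol ether to free HCl.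

**Step 8**
Reactants: 14 coumalic acid (2-oxo-2H-pyran-5-carboxylic acid)
Product: 15 coumaloyl chloride (2-oxo-2H-pyran-5-carbonyl chloride)
Conditions: (COCl)2, DMF (cat.), CH2Cl2, rt
Reagents that add atoms: oxalyl chloride, O=C(Cl)C(=O)Cl
Why: Standard acid chloride formation through the Vilsmeier-type chloroiminium salt; the pyrone ring is stable to these conditions and 15 is used crude.

**Step 9**
Reactants: 13 1-(chloromethyl)-2-{2-[2-(3-(ethynyloxy)-4,5-dimethoxyphenyl)ethyl]phenoxy}-3,4-dimethoxybenzene; 15 coumaloyl chloride
Product: 17 5-[(2-{2-[2-(3-(ethynyloxy)-4,5-dimethoxyphenyl)ethyl]phenoxy}-3,4-dimethoxyphenyl)acetyl]-2H-pyran-2-one, via benzylzinc chloride 16 (not isolated)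
Conditions: Zn dust, LiCl, THF, 25 °C; then Pd(PPh3)4 (5 mol %), 15 added slowly, THF, 0 °C → rt
Reagents that add atoms: none
Why: LiCl-assisted zinc insertion into a benzylic chloride followed by Negishi acylation; oxidative addition of the acid chloride to zerovalent palladium is fast, and the benzylzinc halide is too weakly basic and nucleophilic to attack the pyrone or, it is expected, to deprotonate the alkyne.

**Step 10**
Reactants: 17 5-[(2-{2-[2-(3-(ethynyloxy)-4,5-dimethoxyphenyl)ethyl]phenoxy}-3,4-dimethoxyphenyl)acetyl]-2H-pyran-2-one
Product: 19 macrocyclic deoxybenzoin tetramethyl ether (ketone carbon on ring B C4, CH2 on ring C C1), via bridged lactone cycloadduct 18 (not isolated)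
Conditions: PhCl, 130 °C, 1 mM (17 added by syringe pump), BHT (cat.)
Reagents that add atoms: none
Why: The electron-poor 5-acyl-2-pyrone acts as diene and the electron-rich aryl ynol ether as dienophile in an inverse-demand [4+2] addition across pyrone C3 and C6, giving the 2-oxabicyclo[2.2.2]octadienone 18, which loses CO2 by retro-[4+2] to the benzene. The closest known reaction type is the thermal benzannulation of coumalate-type pyrones with electron-rich alkynes, together with intramolecular pyrone Diels–Alder closures of cyclophanes; an aryl ynol ether as the tethered dienophile is the untried element, so the temperature window is the open question. Ring B closes by cycloaddition then cycloreversion from four pyrone carbons and the two alkyne carbons, forming ring B C1–C2 and C5–C6. The 17-membered macrocycle closes at the same time as the tether ring of the intramolecular addition, running through pyrone C5, C6 and both alkyne carbons. No stereocentre remains, since the two bridgehead centres of 18 are erased on aromatisation. The step needs para orientation, which follows from the polarity match: the nucleophilic terminal alkyne carbon bonds to the electrophilic pyrone C6 and the oxygen-bearing carbon to C3, whereas the reversed orientation would give the meta isomer in a 16-membered ring. It also needs intramolecular reaction, which high dilution and slow addition should favour. The aryl ynol ether has no hydrogen positioned for retro-ene loss of ketene, so it should tolerate the temperature.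

**Step 11**
Reactants: 19 macrocyclic deoxybenzoin tetramethyl ether
Product: 20 macrocyclic bis(bibenzyl) tetramethyl ether
Conditions: Et3SiH, CF3CO2H, CH2Cl2, rt → 40 °C
Reagents that add atoms: none
Why: Ionic hydrogenation; protonation and hydride transfer give the benzylic alcohol and then the cation, which the para-aryloxy oxygen of ring B stabilises, and a second hydride gives CH2. Any stilbene formed by elimination is reduced to the same product.

**Step 12**
Reactants: 20 macrocyclic bis(bibenzyl) tetramethyl ether
Product: 21 target macrocycle (CNP0114693.0)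
Conditions: BBr3, CH2Cl2, −78 °C → rt; then H2O
Reagents that add atoms: none
Why: Lewis-acid cleavage of aryl methyl ethers by bromide attack on the boron-activated O–CH3 group; diaryl ethers are not cleaved, and an oxygen-free work-up protects the catechols.

## Compound list

1 | 3-hydroxy-4,5-dimethoxybenzaldehyde | O=Cc1cc(O)c(OC)c(OC)c1 | starting material
2 | trichloroethylene | ClC=C(Cl)Cl | starting material
3 | 3-{[(E)-1,2-dichloroethenyl]oxy}-4,5-dimethoxybenzaldehyde | O=Cc1cc(O/C(Cl)=C\Cl)c(OC)c(OC)c1 | intermediate
4 | (2-hydroxybenzyl)triphenylphosphonium bromide | [Br-].Oc1ccccc1C[P+](c1ccccc1)(c1ccccc1)c1ccccc1 | starting material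
5 | 2-[2-(3-{[(E)-1,2-dichloroethenyl]oxy}-4,5-dimethoxyphenyl)ethenyl]phenol, E/Z mixture at the stilbene bond | Oc1ccccc1C=Cc1cc(O/C(Cl)=C\Cl)c(OC)c(OC)c1 | intermediate
6 | 2-[2-(3-{[(E)-1,2-dichloroethenyl]oxy}-4,5-dimethoxyphenyl)ethyl]phenol | Oc1ccccc1CCc1cc(O/C(Cl)=C\Cl)c(OC)c(OC)c1 | intermediate
7 | 2-fluoro-3,4-dimethoxybenzaldehyde | O=Cc1ccc(OC)c(OC)c1F | starting material
8 | 2-{2-[2-(3-{[(E)-1,2-dichloroethenyl]oxy}-4,5-dimethoxyphenyl)ethyl]phenoxy}-3,4-dimethoxybenzaldehyde | O=Cc1ccc(OC)c(OC)c1Oc1ccccc1CCc1cc(O/C(Cl)=C\Cl)c(OC)c(OC)c1 | intermediate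
9 | (2-{2-[2-(3-{[(E)-1,2-dichloroethenyl]oxy}-4,5-dimethoxyphenyl)ethyl]phenoxy}-3,4-dimethoxyphenyl)methanol | OCc1ccc(OC)c(OC)c1Oc1ccccc1CCc1cc(O/C(Cl)=C\Cl)c(OC)c(OC)c1 | intermediate
10 | dilithium alkoxide–acetylide of 11 | [Li]OCc1ccc(OC)c(OC)c1Oc1ccccc1CCc1cc(OC#C[Li])c(OC)c(OC)c1 | intermediate (not isolated)
11 | (2-{2-[2-(3-(ethynyloxy)-4,5-dimethoxyphenyl)ethyl]phenoxy}-3,4-dimethoxyphenyl)methanol | OCc1ccc(OC)c(OC)c1Oc1ccccc1CCc1cc(OC#C)c(OC)c(OC)c1 | intermediate
12 | benzylic mesylate of 11 | CS(=O)(=O)OCc1ccc(OC)c(OC)c1Oc1ccccc1CCc1cc(OC#C)c(OC)c(OC)c1 | intermediate (not isolated)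
13 | 1-(chloromethyl)-2-{2-[2-(3-(ethynyloxy)-4,5-dimethoxyphenyl)ethyl]phenoxy}-3,4-dimethoxybenzene | ClCc1ccc(OC)c(OC)c1Oc1ccccc1CCc1cc(OC#C)c(OC)c(OC)c1 | intermediate
14 | coumalic acid | O=C(O)c1ccc(=O)oc1 | starting material
15 | coumaloyl chloride | O=C(Cl)c1ccc(=O)oc1 | intermediate
16 | benzylzinc chloride from 13 | Cl[Zn]Cc1ccc(OC)c(OC)c1Oc1ccccc1CCc1cc(OC#C)c(OC)c(OC)c1 | intermediate (not isolated)
17 | 5-[(2-{2-[2-(3-(ethynyloxy)-4,5-dimethoxyphenyl)ethyl]phenoxy}-3,4-dimethoxyphenyl)acetyl]-2H-pyran-2-one | C#COc1cc(CCc2ccccc2Oc2c(CC(=O)c3ccc(=O)oc3)ccc(OC)c2OC)cc(OC)c1OC | intermediate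
18 | bridged 2-oxabicyclo[2.2.2]octadienone cycloadduct, racemic, one enantiomer drawn | O=C1O[C@@H]2C=C(Oc3cc(CCc4ccccc4Oc4c(C5)ccc(OC)c4OC)cc(OC)c3OC)[C@H]1C=C2C5=O | intermediate (not isolated)
19 | macrocyclic deoxybenzoin tetramethyl ether, ketone on ring B | COc1cc2cc(c1OC)Oc1ccc(cc1)C(=O)Cc1ccc(OC)c(OC)c1Oc1ccccc1CC2 | intermediate
20 | macrocyclic bis(bibenzyl) tetramethyl ether | COc1cc2cc(c1OC)Oc1ccc(cc1)CCc1ccc(OC)c(OC)c1Oc1ccccc1CC2 | intermediate
21 | target macrocycle CNP0114693.0 | Oc1cc2cc(c1O)Oc1ccc(cc1)CCc1ccc(O)c(O)c1Oc1ccccc1CC2 | target

## Step count and risk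

Total step count: 12. Longest linear sequence: 11 steps (steps 1–7 and 9–12, from 1 to 21); step 8 is a one-step side branch.

**Step 10 (key step).** Three processes can defeat it. Intermolecular cycloaddition and oligomerisation can compete with ring closure. The addition can occur in the reversed orientation, which closes a 16-membered meta-bridged ring. The ynol ether can be lost by hydration or thermal decomposition before it reacts.
Fallback, from 11 back to 20: keep the benzannulation but make it intermolecular, and close the macrocycle separately by a carbonyl coupling.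
- Heating 11 with methyl coumalate in toluene should give, through the bridged lactone adduct F1 (not isolated) and loss of CO2, methyl 4-[5-(2-{2-[6-(hydroxymethyl)-2,3-dimethoxyphenoxy]phenyl}ethyl)-2,3-dimethoxyphenoxy]benzoate F2.
- LiAlH4 would give the diol F3, and MnO2 the dialdehyde F4.
- A McMurry coupling (TiCl4, Zn, THF, reflux, high dilution) would close the macrocyclic stilbene F5, and H2 over Pd/C would give 20.

**Step 9.** The benzylzinc reagent may be quenched by the acidic alkyne C–H, giving an alkynylzinc that is then acylated. The nucleophilic alkyne carbon may also be acylated directly by 15 under zinc chloride catalysis, and Wurtz-type homocoupling can occur during insertion.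
Fallback, from 9 back to 20: carry the alkyne with a trimethylsilyl cap that is removed tracelessly.
- The dianion 10, generated as in step 6, is quenched with Me3SiCl to the bis-silyl compound F6 (not isolated), whose O–Si bond is cleaved on work-up to the C-silyl ynol ether alcohol F7.
- Mesylation to F8 (not isolated) and chloride displacement give the chloride F9.
- Zinc insertion gives the benzylzinc chloride F10 (not isolated), and acylation with 15 under Pd(PPh3)4 gives the silyl pyrone ketone F11.
- Heating as in step 10 passes through the bridged adduct F12 (not isolated) to the macrocyclic silyl ketone F13, with silicon ortho to the ring B oxygen.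
- The conditions of step 11 then reduce the ketone and protodesilylate the activated aryl silane to give 20.

**Step 4.** The displacement may stall, because the para-methoxy group weakens activation by the formyl group and both partners are ortho-substituted. Forcing conditions may then degrade the aldehyde.
Fallback, from 6 back to 8: a copper-catalysed Ullmann ether coupling of 6 with 2-bromo-3,4-dimethoxybenzaldehyde (CuI, N,N-dimethylglycine, Cs2CO3, dioxane, 90 °C) gives 8 directly. This fallback makes no new compound (F0).

**Step 3.** Reduction of the stilbene may be incomplete, or the dichlorovinyl ether may be partly reduced, because selectivity rests only on the different reactivity of the two double bonds toward diimide.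
Fallback, from 1 back to 8: mask the phenol, hydrogenate catalytically and install the dichlorovinyl ether afterwards.
- MOMCl with iPr2NEt converts 1 into 3,4-dimethoxy-5-(methoxymethoxy)benzaldehyde F14.
- Wittig reaction with 4 gives the stilbene phenol F15, and H2 over Pd/C the bibenzyl phenol F16.
- SNAr with 7 gives the diaryl ether aldehyde F17, and aqueous HCl in THF frees the phenol aldehyde F18.
- Treatment with 2 and K2CO3 in DMF gives 8.

## Further compounds

F1 | step 10 | bridged lactone adduct of 11 with methyl coumalate, racemic, not isolated | O=C1O[C@@H]2C=C(Oc3cc(CCc4ccccc4Oc4c(CO)ccc(OC)c4OC)cc(OC)c3OC)[C@H]1C=C2C(=O)OC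
F2 | step 10 | methyl 4-[5-(2-{2-[6-(hydroxymethyl)-2,3-dimethoxyphenoxy]phenyl}ethyl)-2,3-dimethoxyphenoxy]benzoate | COC(=O)c1ccc(cc1)Oc1cc(CCc2ccccc2Oc2c(CO)ccc(OC)c2OC)cc(OC)c1OC
F3 | step 10 | diol from reduction of F2 | OCc1ccc(cc1)Oc1cc(CCc2ccccc2Oc2c(CO)ccc(OC)c2OC)cc(OC)c1OC
F4 | step 10 | dialdehyde from oxidation of F3 | O=Cc1ccc(cc1)Oc1cc(CCc2ccccc2Oc2c(C=O)ccc(OC)c2OC)cc(OC)c1OC
F5 | step 10 | macrocyclic stilbene tetramethyl ether, Z drawn, either isomer serves | COc1cc2cc(c1OC)Oc1ccc(cc1)/C=C\c1ccc(OC)c(OC)c1Oc1ccccc1CC2
F6 | step 9 | O,C-bis(trimethylsilyl) compound, not isolated | C[Si](C)(C)OCc1ccc(OC)c(OC)c1Oc1ccccc1CCc1cc(OC#C[Si](C)(C)C)c(OC)c(OC)c1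
F7 | step 9 | C-silyl ynol ether alcohol | OCc1ccc(OC)c(OC)c1Oc1ccccc1CCc1cc(OC#C[Si](C)(C)C)c(OC)c(OC)c1
F8 | step 9 | benzylic mesylate of F7, not isolated | CS(=O)(=O)OCc1ccc(OC)c(OC)c1Oc1ccccc1CCc1cc(OC#C[Si](C)(C)C)c(OC)c(OC)c1
F9 | step 9 | benzylic chloride from F7 | ClCc1ccc(OC)c(OC)c1Oc1ccccc1CCc1cc(OC#C[Si](C)(C)C)c(OC)c(OC)c1
F10 | step 9 | benzylzinc chloride from F9, not isolated | Cl[Zn]Cc1ccc(OC)c(OC)c1Oc1ccccc1CCc1cc(OC#C[Si](C)(C)C)c(OC)c(OC)c1
F11 | step 9 | silyl-capped pyrone ketone | C[Si](C)(C)C#COc1cc(CCc2ccccc2Oc2c(CC(=O)c3ccc(=O)oc3)ccc(OC)c2OC)cc(OC)c1OC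
F12 | step 9 | bridged lactone adduct from F11, racemic, not isolated | O=C1O[C@@H]2C([Si](C)(C)C)=C(Oc3cc(CCc4ccccc4Oc4c(C5)ccc(OC)c4OC)cc(OC)c3OC)[C@H]1C=C2C5=O
F13 | step 9 | macrocyclic ketone with trimethylsilyl on ring B ortho to oxygen | COc1cc2cc(c1OC)Oc1ccc(cc1[Si](C)(C)C)C(=O)Cc1ccc(OC)c(OC)c1Oc1ccccc1CC2
F0 | step 4 | none | none
F14 | step 3 | 3,4-dimethoxy-5-(methoxymethoxy)benzaldehyde | O=Cc1cc(OCOC)c(OC)c(OC)c1
F15 | step 3 | 2-{2-[3,4-dimethoxy-5-(methoxymethoxy)phenyl]ethenyl}phenol, E/Z mixture | Oc1ccccc1C=Cc1cc(OCOC)c(OC)c(OC)c1
F16 | step 3 | 2-{2-[3,4-dimethoxy-5-(methoxymethoxy)phenyl]ethyl}phenol | Oc1ccccc1CCc1cc(OCOC)c(OC)c(OC)c1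
F17 | step 3 | 2-(2-{2-[3,4-dimethoxy-5-(methoxymethoxy)phenyl]ethyl}phenoxy)-3,4-dimethoxybenzaldehyde | O=Cc1ccc(OC)c(OC)c1Oc1ccccc1CCc1cc(OCOC)c(OC)c(OC)c1
F18 | step 3 | 2-{2-[2-(3-hydroxy-4,5-dimethoxyphenyl)ethyl]phenoxy}-3,4-dimethoxybenzaldehyde | O=Cc1ccc(OC)c(OC)c1Oc1ccccc1CCc1cc(O)c(OC)c(OC)c1
A1 | alternative 1 | macrocyclic bromophenol diaryl ether with dichlorinated ring B | Brc1cc2cc(c1O)Oc1c(Cl)cc(cc1Cl)CCc1ccc(OC)c(OC)c1Oc1ccccc1CC2
A2 | alternative 1 | seco bis-phenol with dibromophenol ring A and dichlorophenol ring B | Oc1c(Br)cc(CCc2ccccc2Oc2c(CCc3cc(Cl)c(O)c(Cl)c3)ccc(OC)c2OC)cc1Br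
A3 | alternative 2 | macrocyclic nitro diaryl ether tetramethyl ether | COc1cc2cc(c1OC)Oc1ccc(cc1[N+](=O)[O-])CCc1ccc(OC)c(OC)c1Oc1ccccc1CC2
A4 | alternative 2 | seco ring A phenol with 4-fluoro-3-nitrophenyl ring B | COc1cc(CCc2ccccc2Oc2c(CCc3ccc(F)c([N+](=O)[O-])c3)ccc(OC)c2OC)cc(O)c1OC
A5 | alternative 3 | macrocyclic deoxybenzoin tetramethyl ether with ketone on ring C | COc1cc2cc(c1OC)Oc1ccc(cc1)CC(=O)c1ccc(OC)c(OC)c1Oc1ccccc1CC2
A6 | alternative 3 | seco ring B arylacetic acid | OC(=O)Cc1ccc(cc1)Oc1cc(CCc2ccccc2Oc2cccc(OC)c2OC)cc(OC)c1OC
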